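Watch J first.

| flask | J | L | temperature | remark | time |
|---|---|---|---|---|---|
| north | 0.025 M | 2 equiv | −25 °C | run made earlier |  |
| south | 0.038 M | 2 equiv | 0 °C | run made earlier |  |
| north-west | 0.050 M | 1 equiv | −25 °C | run made earlier |  |
| Tuesday's | 0.050 M | 2.00 equiv | 0 °C |  | 4.0 h |
| Friday's | 0.050 M | 2.00 equiv | −20 °C |  | 4.0 h |
| Sunday's | 0.050 M | 2.00 equiv | 20 °C |  | 4.0 h |

north run (percent of the J charged)

| time / h | J / % | X / % | D / % | Z / % | G / % |
|---|---|---|---|---|---|
| 0.200 | 98.5 | 0 | 0 | 1.4 | 0 |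
| 0.417 | 96.5 | 0 | 0.1 | 3.0 | 0.2 |
| 1.00 | 91.6 | 0 | 1.4 | 5.9 | 0.5 |
| 2.50 | 80.0 | 0.4 | 4.5 | 10.4 | 4.2 |

south run (percent of the J charged)

| time / min | J / % | X / % | D / % | Z / % | G / % |
|---|---|---|---|---|---|
| 4.00 | 94.7 | 0 | 0.9 | 4.4 | 0.4 |
| 10.0 | 86.9 | 0 | 3.8 | 7.9 | 1.6 |
| 20.0 | 74.9 | 0 | 7.7 | 11.5 | 4.6 |
| 60.0 | 41.2 | 1.3 | 15.2 | 20.8 | 19.8 |

north-west run (percent of the J charged)

| time / h | J / % | X / % | D / % | Z / % | G / % |
|---|---|---|---|---|---|
| 0.333 | 97.1 | 0 | 0.4 | 2.6 | 0 |
| 0.833 | 93.0 | 0 | 0.6 | 4.7 | 1.4 |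
| 1.50 | 87.3 | 0.5 | 2.6 | 7.5 | 2.8 |
| 2.50 | 80.4 | 0 | 4.5 | 8.7 | 5.8 |

(scatter of a reading: 0.3 percentage points)

- percent here means J units held: one G counts as two
- what was read earlier has a scatter of 0.3 percentage points, one standard deviation

* which of these there is most of at the end, counted by the J in it, Tuesday's (Z / X / G / D / J)
* which of these there is most of at the end, counted by the J in it, Friday's (Z / X / G / D / J)
* which of these there is most of at the end, counted by the J in it, Sunday's (Z / X / G / D / J)
* the largest of these amounts at the end, in percent of the J charged, Tuesday's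
* the largest of these amounts at the end, in percent of the J charged, Friday's
* the largest of these amounts at the end, in percent of the J charged, Sunday's

What J has lost is what the products share, so the reckoning here stays with Friday's and asks how far J has fallen. Start with the main step, J taken up by L. North and north-west held the same [L], 0.0500 M, at different [J], yet J read 80.0 % and 80.4 % at 2.50 h. J therefore falls by a steady fraction per hour, read as 0.0893 h⁻¹ at −25 °C. South, at [L] 0.0760 M, reads 0.887 h⁻¹ at 0 °C. No pair of runs changes [L] at one temperature, so taking the loss as proportional to [L] is a choice made here. Per unit of [L], south then runs 6.54 times faster than north. Placing −20 °C on a straight line in the logarithm between the two temperatures, and scaling to Friday's [L], gives the clock of J, the pseudo-first-order fraction of J lost per hour: 0.260 h⁻¹. After 4.0 h, Friday's J stands at 35.4 %.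

Now let L drain. Each J lost by the main step takes one L, so Friday's [L] sinks by at most 32.3 % of its charge. The clock holds [L] at its charge and this reckoning makes no correction for that drain, so the number stands as an estimate.

Then add the rest: Z, D, G and X share the lost J. South's largest share among them is Z, and the same proportion on Friday's gives 22.9 %, less than J. So J should hold most.

The forecast names G, J and G for Tuesday's, Friday's and Sunday's, at 47 % (39 % to 54 %), 50 % (33 % to 60 %) and 43 % (33 % to 52 %). On Friday's its grounds are “k ≈ 0.15 /h gives J ≈ 55, or about 35 if first order in L”, and its figure stands higher than the clock's.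

The flasks give G at 46.4 % on Tuesday's, J at 35.5 % on Friday's and G at 49.7 % on Sunday's.

    Q + L → E + X (k = 6.20 × 10⁻⁴ M⁻¹ s⁻¹, Ea = 68.0 kJ mol⁻¹)
    J + L → E + Z (k = 6.90 × 10⁻⁴ M⁻¹ s⁻¹, Ea = 43.0 kJ mol⁻¹)
    J + Z → G (k = 0.00200 M⁻¹ s⁻¹, Ea = 42.0 kJ mol⁻¹)
    Z + L → E + Q (k = 8.50 × 10⁻⁵ M⁻¹ s⁻¹, Ea = 69.0 kJ mol⁻¹)
    Z ⇌ D (K = 1.80, k = 1.90 × 10⁻⁴ s⁻¹, Ea = 73.0 kJ mol⁻¹, ΔH = −25.0 kJ mol⁻¹)
    (constants at −20 °C)

Friday's J ends at 35.5 %, beside the clock's 35.4 %. The neighbouring flask is Friday's with 0.500 equiv of L, a quarter of the charge. Its clock is scaled down in the same proportion to 0.0650 h⁻¹, which puts J at 77.1 % after 4.0 h. That flask ends with 77.1 % of its J, and beside it stand G at 10.5 %, D at 6.69 % and Z at 5.61 %.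

The earlier runs and the new flask are simulated from invented constants; noise was put on by code.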